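## Retrosynthetic overview

- The strategy rests on the 2,5-disubstituted furan ring. Its two alpha carbons, C2 (bearing CH2CO2H) and C5 (bearing n-hexadecyl), both bond to the ring oxygen, so the ring is the dehydrated form of a cis-3,6-disubstituted 3,6-dihydro-1,2-dioxine, and its four carbons are C3 to C6 of a linear C22 (3E,5E)-3,5-dienoate.
- Furan ⇒ cis-gamma-hydroxy enone ⇒ 1,2-dioxine ⇒ methyl (3E,5E)-docosa-3,5-dienoate + singlet oxygen ([4+2]).
- Diene ⇒ C4–C5 sp2–sp2 Negishi union of (E)-octadec-1-enylzinc chloride (from 1-octadecyne) with methyl (E)-4-iodobut-3-enoate (from 3-butyn-1-ol).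
- Ring order: the six-membered 1,2-dioxine is closed first by cycloaddition and opened at O–O, then the furan is closed at oxygen with loss of water; ester hydrolysis comes last.

Key step: step 7

Remark: the target is achiral. Dioxine 13 and hydroxy enone 14 are racemic (the SMILES of 13 shows one enantiomer of the cis compound), and their stereocentres vanish on aromatisation. Reagents are named in the Conditions lines and carry no compound number.

## Route

Step 1
Reactants: 1 3-butyn-1-ol
Product: 2 tert-butyl(but-3-yn-1-yloxy)dimethylsilane
Conditions: TBSCl, imidazole, CH2Cl2, 0 °C to rt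
Reagents that add atoms: tert-butyldimethylsilyl chloride, CC(C)(C)[Si](C)(C)Cl
Why: Imidazole-promoted silylation of the primary alcohol (silyl ether protection) removes the acidic O–H, so that the zirconium hydride of the next step is spent only on the alkyne.

Step 2
Reactants: 2 tert-butyl(but-3-yn-1-yloxy)dimethylsilane
Product: 4 (E)-tert-butyl[(4-iodobut-3-en-1-yl)oxy]dimethylsilane, via (E)-[4-(tert-butyldimethylsilyloxy)but-1-enyl]zirconocene chloride 3 (not isolated)
Conditions: Cp2Zr(H)Cl, THF, rt, dark; then I2, THF, 0 °C
Reagents that add atoms: iodine, [I][I]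
Why: Hydrozirconation adds Zr–H syn across the terminal alkyne with zirconium at the terminal carbon, and iodinolysis of the C–Zr bond occurs with retention, so the iodoalkene should form as the (E)-isomer (hydrozirconation–iodination).

Step 3
Reactants: 4 (E)-tert-butyl[(4-iodobut-3-en-1-yl)oxy]dimethylsilane
Product: 5 (E)-4-iodobut-3-en-1-ol
Conditions: p-toluenesulfonic acid monohydrate (cat.), MeOH, rt
Reagents that add atoms: none
Why: Acid-catalysed methanolysis of the primary silyl ether (TBS solvolysis) frees the alcohol, and the iodoalkene is inert to catalytic acid at room temperature.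

Step 4
Reactants: 5 (E)-4-iodobut-3-en-1-ol
Product: 7 (E)-4-iodobut-3-enoic acid, via (E)-4-iodobut-3-enal 6 (not isolated)
Conditions: CrO3, H2SO4, H2O, acetone, 0 °C (Jones oxidation); iPrOH quench
Reagents that add atoms: water, O
Why: Jones oxidation carries the primary alcohol through aldehyde 6 and its hydrate to the acid in an acidic medium where no enolate forms, so the C3=C4 alkene should stay beta,gamma and the iodoalkene untouched.

Step 5
Reactants: 7 (E)-4-iodobut-3-enoic acid
Product: 8 methyl (E)-4-iodobut-3-enoate (fragment 2)
Conditions: Me3SiCHN2 (hexane solution), MeOH/toluene, 0 °C to rt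
Reagents that add atoms: trimethylsilyldiazomethane, C[Si](C)(C)C=[N+]=[N-]
Why: Methyl ester formation with a diazoalkane (protonation of the reagent by the acid, desilylation by methanol, O-alkylation of the carboxylate) needs no base, so the alkene is not drawn into conjugation.

Step 6
Reactants: 9 1-octadecyne; 8 methyl (E)-4-iodobut-3-enoate
Product: 12 methyl (3E,5E)-docosa-3,5-dienoate, via (E)-octadec-1-enylzirconocene chloride 10 (not isolated), via (E)-octadec-1-enylzinc chloride 11 (not isolated)
Conditions: 9, Cp2Zr(H)Cl (slightly less than 1 equiv per 9), THF, rt; ZnCl2 (anhydrous, THF), 0 °C; then 8, Pd(PPh3)4 (zerovalent palladium, 5 mol %), THF, rt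
Reagents that add atoms: none
Why: Syn hydrozirconation of 9 fixes the (E)-alkenylmetal, Zr-to-Zn transmetalation gives a non-basic alkenylzinc (fragment 1), and the Negishi coupling retains both alkene geometries and tolerates the ester, so the base-free conditions should deliver the skipped (3E,5E)-diene ester.

Step 7
Reactants: 12 methyl (3E,5E)-docosa-3,5-dienoate
Product: 13 methyl 2-(cis-6-hexadecyl-3,6-dihydro-1,2-dioxin-3-yl)acetate (racemic)
Conditions: O2 (bubbling), 5,10,15,20-tetraphenylporphyrin (cat.), visible light, CH2Cl2, −10 °C; cold work-up, rapid chromatography, no distillation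
Reagents that add atoms: oxygen, O=O
Why: Sensitised excitation of O2 gives singlet oxygen, which adds as a two-electron dienophile to the s-cis conformer of the (E,E)-diene in a concerted suprafacial [4+2] cycloaddition, forming the C3–O and C6–O bonds together. The closest known reaction type is the dye-sensitised photooxygenation of acyclic (E,E)-1,4-disubstituted 1,3-dienes to cis-3,6-disubstituted 3,6-dihydro-1,2-dioxines, a hetero-Diels–Alder reaction. The six-membered 1,2-dioxine ring closes in this single cycloaddition event, and the former C4–C5 single bond becomes the cis ring alkene. The two new stereocentres (C3 and C6 of the dioxine) are set cis to each other by suprafacial addition to a diene whose two alkenes are both E; there is no facial bias, so the product is racemic, which is of no consequence because both centres are lost on aromatisation. The step needs chemoselectivity for cycloaddition over the ene reaction at the allylic C2–H and C7–H bonds and must not let the skipped ester slip into conjugation; the (E,E) geometry with its unhindered s-cis conformer, the ester insulated by one CH2, the neutral aprotic medium and the low temperature should secure this.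

Step 8
Reactants: 13 methyl 2-(cis-6-hexadecyl-3,6-dihydro-1,2-dioxin-3-yl)acetate
Product: 14 methyl (Z)-6-hydroxy-3-oxodocos-4-enoate (racemic)
Conditions: Et3N (0.5 equiv), CH2Cl2, 0 °C to rt; crude product taken on after a short silica plug
Reagents that add atoms: none
Why: In this Kornblum–DeLaMare rearrangement the amine removes the hydrogen on peroxide-bearing C3 as the O–O bond breaks, giving the ketone and the alkoxide and hence the gamma-hydroxy enone with the cis alkene of the ring retained; removal of the C6 hydrogen instead would give the 3-hydroxy-6-oxo isomer, which leads to the same furan.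

Step 9
Reactants: 14 methyl (Z)-6-hydroxy-3-oxodocos-4-enoate
Product: 16 methyl 2-(5-hexadecylfuran-2-yl)acetate, via methyl 2-(5-hexadecyl-2-hydroxy-2,5-dihydrofuran-2-yl)acetate 15 (not isolated)
Conditions: p-toluenesulfonic acid monohydrate (10 mol %), 4 Å molecular sieves, CH2Cl2, rt
Reagents that add atoms: none
Why: In this acid-catalysed cyclodehydration (Paal–Knorr-type furan synthesis) 5-exo-trig addition of the hydroxyl to the ketone gives hemiketal 15, and ionisation of its hydroxyl with loss of the C5 proton is driven by aromatisation, which also removes the remaining stereocentre.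

Step 10
Reactants: 16 methyl 2-(5-hexadecylfuran-2-yl)acetate
Product: 18 2-(5-hexadecylfuran-2-yl)acetic acid (CID10473105), via lithium 2-(5-hexadecylfuran-2-yl)acetate 17 (not isolated)
Conditions: LiOH·H2O, THF/H2O, 0 °C to rt; then 1 M HCl to pH 3 at 0 °C, EtOAc extraction
Reagents that add atoms: lithium hydroxide, [Li+].[OH-]
Why: Saponification of the unhindered methyl ester (acyl–oxygen cleavage by hydroxide) gives the lithium carboxylate, the furan is stable to aqueous base, and brief cold acidification frees the acid without exposing the acid-sensitive ring to strong acid.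

## Compound list

1 | 3-butyn-1-ol | C#CCCO | starting material
2 | tert-butyl(but-3-yn-1-yloxy)dimethylsilane | C#CCCO[Si](C)(C)C(C)(C)C | intermediate
3 | (E)-[4-(tert-butyldimethylsilyloxy)but-1-enyl]zirconocene chloride (not isolated) | CC(C)(C)[Si](C)(C)OCC/C=C/[Zr](Cl)(C1C=CC=C1)C1C=CC=C1 | intermediate
4 | (E)-tert-butyl[(4-iodobut-3-en-1-yl)oxy]dimethylsilane | CC(C)(C)[Si](C)(C)OCC/C=C/I | intermediate
5 | (E)-4-iodobut-3-en-1-ol | OCC/C=C/I | intermediate
6 | (E)-4-iodobut-3-enal (not isolated) | O=CC/C=C/I | intermediate
7 | (E)-4-iodobut-3-enoic acid | OC(=O)C/C=C/I | intermediate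
8 | methyl (E)-4-iodobut-3-enoate (fragment 2) | COC(=O)C/C=C/I | intermediate
9 | 1-octadecyne | CCCCCCCCCCCCCCCCC#C | starting material
10 | (E)-octadec-1-enylzirconocene chloride (not isolated) | CCCCCCCCCCCCCCCC/C=C/[Zr](Cl)(C1C=CC=C1)C1C=CC=C1 | intermediate
11 | (E)-octadec-1-enylzinc chloride (fragment 1, not isolated) | CCCCCCCCCCCCCCCC/C=C/[Zn]Cl | intermediate
12 | methyl (3E,5E)-docosa-3,5-dienoate | CCCCCCCCCCCCCCCC/C=C/C=C/CC(=O)OC | intermediate
13 | methyl 2-(cis-6-hexadecyl-3,6-dihydro-1,2-dioxin-3-yl)acetate, racemic, drawn as (3R,6S) | CCCCCCCCCCCCCCCC[C@H]1C=C[C@@H](CC(=O)OC)OO1 | intermediate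
14 | methyl (Z)-6-hydroxy-3-oxodocos-4-enoate, racemic | CCCCCCCCCCCCCCCCC(O)/C=C\C(=O)CC(=O)OC | intermediate
15 | methyl 2-(5-hexadecyl-2-hydroxy-2,5-dihydrofuran-2-yl)acetate (not isolated) | CCCCCCCCCCCCCCCCC1C=CC(O)(CC(=O)OC)O1 | intermediate
16 | methyl 2-(5-hexadecylfuran-2-yl)acetate | CCCCCCCCCCCCCCCCc1ccc(CC(=O)OC)o1 | intermediate
17 | lithium 2-(5-hexadecylfuran-2-yl)acetate (not isolated) | [Li+].CCCCCCCCCCCCCCCCc1ccc(CC(=O)[O-])o1 | intermediate
18 | 2-(5-hexadecylfuran-2-yl)acetic acid, CID10473105 | CCCCCCCCCCCCCCCCc1ccc(CC(=O)O)o1 | target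

## Step count

Total steps: 10. Longest linear sequence: 10 steps (steps 1 to 10, from 3-butyn-1-ol); 1-octadecyne enters at step 6.

## Steps most likely to fail

1. Step 7 (photooxygenation). The ene reaction at the allylic C–H bonds may outrun the cycloaddition. The cycloaddition may also be too slow for an unactivated 1,4-dialkyl diene, so that the peroxide decomposes on long irradiation. The fallback sets out from 12 and comes back at 16, and needs no peroxide. Monoepoxidation with mCPBA (1 equiv, NaHCO3-buffered CH2Cl2, 0 °C) should give the racemic vinyl oxiranes methyl (E)-4-(trans-3-hexadecyloxiran-2-yl)but-3-enoate F1 and methyl 2-[trans-3-((E)-octadec-1-enyl)oxiran-2-yl]acetate F2. They need not be separated, because Cu(hfacac)2 (copper bis(hexafluoroacetylacetonate), divalent copper, catalytic, hot toluene) ring-expands either vinyl oxirane to the same methyl 2-(5-hexadecyl-2,5-dihydrofuran-2-yl)acetate F3 (cis/trans mixture). Dehydrogenation of F3 with DDQ (dioxane, rt to 60 °C) should then give furan ester 16.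

2. Step 8 (Kornblum–DeLaMare rearrangement). The amine may instead remove a proton alpha to the ester and trigger beta-elimination of the peroxide oxygen, opening the ring to a dienyl hydroperoxide. The hydroxy enone may also oligomerise under base. A neutral variant with catalytic Co(salen) (divalent cobalt) is only a change of promoter; the fallback proper avoids base altogether. It sets out from 13 and comes back at 14. Zn dust and AcOH (CH2Cl2, 0 °C) should cleave the O–O bond reductively to methyl rel-(3R,6S,Z)-3,6-dihydroxydocos-4-enoate F4. Activated MnO2 (CH2Cl2, rt) should then oxidise one of the two allylic carbinols, giving 14 together with its regioisomer methyl (Z)-3-hydroxy-6-oxodocos-4-enoate F5; both enter step 9 and converge on 16.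

3. Step 6 (hydrozirconation, transmetalation, Negishi coupling). Incomplete Zr-to-Zn exchange or a slow coupling may let palladium hydride species drag the skipped alkene into conjugation with the ester, and residual zirconium hydride may reduce the ester. The fallback joins the fragments at the alcohol oxidation level with boron and oxidises afterwards; it sets out from 9 and 5 and comes back at 12. Hydroboration of 9 with pinacolborane (Cp2Zr(H)Cl cat., Et3N cat., 60 °C) should give 2-[(E)-octadec-1-enyl]-4,4,5,5-tetramethyl-1,3,2-dioxaborolane F6. Suzuki–Miyaura coupling of F6 with iodo alcohol 5 (Pd(PPh3)4, zerovalent palladium, aqueous NaOH, THF, 50 °C; base is harmless here because no ester is present) should give (3E,5E)-docosa-3,5-dien-1-ol F7. Jones oxidation (CrO3, H2SO4, acetone, 0 °C) should give (3E,5E)-docosa-3,5-dienoic acid F8, and trimethylsilyldiazomethane in MeOH/toluene should return diene ester 12.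

## Further compounds

F1 | step 7 | methyl (E)-4-(trans-3-hexadecyloxiran-2-yl)but-3-enoate, racemic | CCCCCCCCCCCCCCCC[C@@H]1O[C@H]1/C=C/CC(=O)OC
F2 | step 7 | methyl 2-[trans-3-((E)-octadec-1-enyl)oxiran-2-yl]acetate, racemic | CCCCCCCCCCCCCCCC/C=C/[C@@H]1O[C@H]1CC(=O)OC
F3 | step 7 | methyl 2-(5-hexadecyl-2,5-dihydrofuran-2-yl)acetate, cis/trans mixture | CCCCCCCCCCCCCCCCC1C=CC(CC(=O)OC)O1
F4 | step 8 | methyl rel-(3R,6S,Z)-3,6-dihydroxydocos-4-enoate, racemic | CCCCCCCCCCCCCCCC[C@H](O)\C=C/[C@@H](CC(=O)OC)O
F5 | step 8 | methyl (Z)-3-hydroxy-6-oxodocos-4-enoate, racemic | CCCCCCCCCCCCCCCCC(=O)/C=C\C(O)CC(=O)OC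
F6 | step 6 | 2-[(E)-octadec-1-enyl]-4,4,5,5-tetramethyl-1,3,2-dioxaborolane | CCCCCCCCCCCCCCCC/C=C/B1OC(C)(C)C(C)(C)O1
F7 | step 6 | (3E,5E)-docosa-3,5-dien-1-ol | CCCCCCCCCCCCCCCC/C=C/C=C/CCO
F8 | step 6 | (3E,5E)-docosa-3,5-dienoic acid | CCCCCCCCCCCCCCCC/C=C/C=C/CC(=O)O
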